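# Proposed synthesis of CNP0106875.1 (compound 30)

## Analysis of the target

Compound 30 is an open propan-1-one chain rather than a fused polycycle: its C2 (called Cα below) carries the carbonyl of a 2,4,6-trihydroxybenzoyl unit, C3 of a 5,7-dihydroxy-4H-chromen-4-one (O1, C2–C4, C4a, C5–C8, C8a) and a bis(4-hydroxyphenyl)methyl group. Cα is the only stereocentre and is R (aroyl carbon > chromone C3 > diarylmethyl carbon > H); the neighbouring methine bears two identical aryl rings and is not stereogenic, so only absolute configuration has to be controlled. The Cα–H bond is α to the aryl ketone and allylic to C2=C3, so once the ketone exists it is acidic and racemisation by enolisation is the main threat. Further sensitive features are the seven phenols, the chromone (opened at C2 by hydroxide or alkoxide) and the phloroglucinol-type rings, which make any benzylic leaving group on them ionise in acid. The difficulty is to create a centre flanked by three bulky substituents in one enantiomer and to carry it through heterocycle formation and global deprotection. The strategy rests on chromone C2 being an unsubstituted CH between O1 and C3. It can enter as the carbonyl carbon of a formate ester on the C8a oxygen and be joined to C3 by olefination if C3 is a phosphorus ylide carbon stabilised by the C4 carbonyl, while Cα is kept next to a silyl-protected carbinol and not next to a ketone.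

## Retrosynthetic reasoning

**30 to 29.** The seven O–benzyl bonds are cut last. The phenols must be masked through enolate, ylide and acylation chemistry, and benzyl ethers are removed by neutral hydrogenolysis, which the acidic Cα–H of ketone 29 requires. Ethers that need a strong Lewis acid for cleavage would put the stereocentre at risk at the very end.

**29 to 28 to 27.** The aryl ketone is traced back to the carbinol 28 and its silyl ether 27. This keeps Cα without a ketone neighbour through fragment coupling and ring formation; the forward steps are a buffered desilylation and a neutral oxidation. The carbinol configuration is irrelevant because it is erased.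

**27 to 26 (key disconnection).** The C2=C3 bond is cut. Only C2 is missing from an ortho-oxygenated aryl ketone, so it is placed on O1 as the formate of 26, and C3 becomes the carbon of an acyl-stabilised ylide. A cut at O1–C2 or at C4–C4a would need base or acid next to the chain, whereas this closure is thermal and base-free. The forward reaction must olefinate an ester carbonyl chemoselectively.

**26 to 25 to 24.** The formate is too labile to survive ylide acylation, so it is put on last onto phenol 25. The phenol in turn is carried through the acylation as the acetate 24.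

**24 to 15 + 21.** The C3–C4 bond is cut, which joins two fragments of similar size. Ylide 22, made from phosphonium salt 15, is acylated by acid chloride 21 (through salt 23); 21 delivers ring A and C4.

**15 to 13.** The C–P bond is formed by displacement at the primary carbon of triflate 14, made from alcohol 13.

**13 to 12 to 11.** The primary alcohol arises by reductive removal of the auxiliary from the silylated aldol 12. The imide carbonyl that controlled the stereochemistry thus becomes the future C3.

**11 to 6 + 9.** The Cα–carbinol bond is cut as an aldol. Boron enolate 10 of imide 6 adds to aldehyde 9, which sets Cα under auxiliary control and installs the phloroglucinol ring directly at the carbinol oxidation level.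

**6 to 4 + 5; 4 to 1 + 2.** The second aryl group is added by conjugate addition of 5 to enoyl imide 4. Both aryl groups are equal, so no stereocentre arises. 4 comes from acid 1 and auxiliary 2 through anhydride 3.

**Benzylated building blocks.** The formyl C–C bond of 9 is cut, leading to the symmetric triether 7; the forward reaction is a ring formylation through iminium salt 8. 21 comes from 16 and 17 through 18, 19 and 20.

## Alternatives that were turned down

**Alternative 1:** Both aryl–carbonyl bonds (the aryl–C(=O) bond of the trihydroxybenzoyl group and C4–C4a) are cut, leading to two molecules of phloroglucinol A3 and (2S)-2-[bis(4-hydroxyphenyl)methyl]butanedioic acid A2. In the forward sense a Lewis-acid-mediated double Friedel–Crafts acylation gives the diketone (2S)-2-[bis(4-hydroxyphenyl)methyl]-1,4-bis(2,4,6-trihydroxyphenyl)butane-1,4-dione A1, and a one-carbon unit is then inserted at the C3 methylene.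
- For: it is by far the shortest plan, needs no protecting groups on the phloroglucinol rings and builds both aryl ketones at once from the cheapest arene.
- Against: in A1 the stereocentre is α to an aryl ketone from the moment it forms and sits in hot Lewis acid. A 1,4-diketone under acid also dehydrates to a furan (Paal–Knorr), which deletes the centre. A2 tends to close to its cyclic anhydride, and after the first acylation the γ-keto acid prefers enol-lactone formation to a second acylation. A3 is prone to O-acylation and double acylation on one ring. The later one-carbon insertion needs an enolate or enamine at C3 next to the enolisable Cα.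
- Comparison: on step count and protecting-group economy this alternative is clearly stronger. The chosen route in exchange makes both aryl ketones without acid and, once the auxiliary has been removed in step 6, keeps Cα without a carbonyl neighbour until step 17.

**Alternative 2:** The C3–C4 bond of a chroman-4-one is cut. A carbene from a chiral triazolium salt turns the aldehyde of 2-{[4,4-bis(4-methoxyphenyl)-3-(2,4,6-trimethoxybenzoyl)but-2-en-1-yl]oxy}-4,6-dimethoxybenzaldehyde A5 into an acyl anion equivalent that adds to the tethered enone. This gives (3R)-5,7-dimethoxy-3-[(2R)-1,1-bis(4-methoxyphenyl)-3-oxo-3-(2,4,6-trimethoxyphenyl)propan-2-yl]-2,3-dihydro-4H-chromen-4-one A4, which still needs dehydrogenation at C2–C3 and ether cleavage.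
- For: the induction is catalytic, no auxiliary is used, A5 is assembled by a simple O-alkylation, and closure of salicylaldehyde-derived substrates to chromanones is the best-behaved Stetter case.
- Against: the acceptor is an α-branched enone with the bulky diarylmethyl group on its α-carbon and a 2,6-disubstituted aroyl group twisted out of conjugation, so it is a poor acceptor. The only centre that survives to the target, Cα, is not set by the catalyst directly but by protonation of the enol intermediate. Its sense depends on alkene geometry, and it lies α to the aroyl ketone in a basic medium where it can equilibrate. The dehydrogenation must then be run next to this centre and next to a doubly benzylic C–H.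
- Comparison: this alternative is stronger on catalytic stereo-induction and on step count. The chosen strategy instead sets Cα directly in a closed transition state and keeps it non-enolisable during ring formation.

**Alternative 3:** The C4a–C5 and C8–C8a bonds of ring A are cut. 1-Methoxy-1,3-bis(trimethylsilyloxy)buta-1,3-diene A8 adds across (5S)-5-[bis(4-methoxyphenyl)methyl]-1-ethoxy-6-(2,4,6-trimethoxyphenyl)hex-1-yne-3,6-dione A7. Loss of methanol and desilylation give (2S)-2-[bis(4-methoxyphenyl)methyl]-4-(2-ethoxy-4,6-dihydroxyphenyl)-1-(2,4,6-trimethoxyphenyl)butane-1,4-dione A6.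
- For: the oxygen pattern of ring A is fixed regiochemically, one ortho oxygen is differentiated from the other, and no Friedel–Crafts step or hindered aroyl chloride is needed.
- Against: it builds a ring that the chosen route buys (as 16) and solves neither real problem. Cα is already α to a ketone in A7 and A6, both 1,4-dicarbonyl compounds open to furan formation, and the pyranone ring is still open. The alkoxy ynone is a push–pull alkyne of reduced dienophilicity, the diene can add in conjugate fashion without closing, and the ethyl ether must be cleaved later.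
- Comparison: on regiocontrol in ring A it is as strong as the chosen route. It is weaker on step economy and on stereochemical safety, which the C2=C3 closure of a non-enolisable precursor provides.

Key step: step 15

## Route

Remark on the chemistry: the seven phenols are carried as benzyl ethers so that the last step is a neutral hydrogenolysis. The silyl-protected carbinol centre of 26 and 27 is a spectator that step 17 erases; it is carried in the (S) configuration that the syn aldol of step 4 delivers.

Remark: 1, 2, 5, 7, 16 and 17 are taken as catalogue compounds.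

Step 1
Reactants: 1 (E)-4-(benzyloxy)cinnamic acid; 2 (S)-4-benzyl-2-oxazolidinone
Product: 4 (S)-4-benzyl-3-[(E)-3-(4-benzyloxyphenyl)prop-2-enoyl]oxazolidin-2-one, via mixed pivalic anhydride 3 (not isolated)
Conditions: PivCl, Et3N, THF, −20 °C; then 2, LiCl, −20 °C → rt
Reagents that add atoms: none
Why: N-Acylation of an oxazolidinone through a mixed pivalic anhydride with LiCl/Et3N; the nucleophile attacks the cinnamoyl carbonyl because the pivaloyl carbonyl is shielded by its tert-butyl group, and the auxiliary stereocentre is not touched.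

Step 2
Reactants: 4; 5 4-(benzyloxy)phenylmagnesium bromide
Product: 6 (S)-4-benzyl-3-[3,3-bis(4-benzyloxyphenyl)propanoyl]oxazolidin-2-one
Conditions: 5 (1.6 equiv), CuBr·SMe2 (30 mol %), THF/Me2S, −40 → −10 °C; then 1 M HCl, 0 °C
Reagents that add atoms: none
Why: Copper-catalysed conjugate addition of an aryl Grignard reagent to an N-enoyl oxazolidinone; the incoming aryl group equals the one already on the β-carbon, so that carbon is not stereogenic and no facial selectivity is needed.

Step 3
Reactants: 7 1,3,5-tris(benzyloxy)benzene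
Product: 9 2,4,6-tris(benzyloxy)benzaldehyde, via aryl iminium chloride 8 (not isolated)
Conditions: POCl3 (1.3 equiv), DMF, 0 → 40 °C; then aq. NaOAc, 0 °C → rt
Reagents that add atoms: N,N-dimethylformamide, CN(C)C=O (formyl carbon); water, O (carbonyl oxygen)
Why: Vilsmeier–Haack formylation; the chloroiminium ion from DMF and POCl3 attacks a ring carbon flanked by two ether oxygens, and the three free ring positions of 7 are equivalent by symmetry, so no regiochemical question arises. The iminium group of 8 deactivates the ring against a second attack, hydrolysis on work-up releases the aldehyde, and benzyl ethers tolerate these conditions.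

Step 4
Reactants: 6; 9
Product: 11 (S)-4-benzyl-3-[(2S,3S)-2-[bis(4-benzyloxyphenyl)methyl]-3-hydroxy-3-(2,4,6-tris(benzyloxy)phenyl)propanoyl]oxazolidin-2-one, via boron enolate 10 (not isolated)
Conditions: Bu2BOTf, iPr2NEt, CH2Cl2, 0 °C; 9, −78 → 0 °C; pH 7 buffer, MeOH, 30% H2O2, 0 °C
Reagents that add atoms: none
Why: Evans syn aldol addition; the Z-boron enolate 10 reacts through a chair Zimmerman–Traxler transition state on the face away from the benzyl group of the auxiliary (carbonyl dipoles opposed), which sets Cα as 2S and the carbinol as 3S in one step; binding to boron activates the electron-rich aldehyde, and the buffered oxidative work-up spares the acid-labile benzylic alcohol.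

Step 5
Reactants: 11
Product: 12 tert-butyldimethylsilyl ether of 11 with (2S,3S) configuration retained
Conditions: TBSOTf, 2,6-lutidine, CH2Cl2, −78 → 0 °C
Reagents that add atoms: tert-butyldimethylsilyl triflate, CC(C)(C)[Si](C)(C)OS(=O)(=O)C(F)(F)F
Why: Silylation of a hindered secondary alcohol with a silyl triflate; excess 2,6-lutidine keeps the medium non-acidic so that the electron-rich benzylic C–O bond does not ionise, and capping the hydroxyl blocks retro-aldol cleavage during step 6.

Step 6
Reactants: 12
Product: 13 (2R,3S)-2-[bis(4-benzyloxyphenyl)methyl]-3-(tert-butyldimethylsilyloxy)-3-(2,4,6-tris(benzyloxy)phenyl)propan-1-ol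
Conditions: LiBH4, MeOH (1.1 equiv), THF, 0 °C → rt
Reagents that add atoms: none
Why: Reductive cleavage of the N-acyl oxazolidinone with LiBH4 (hydride attack at the exocyclic carbonyl) to the primary alcohol with recovery of 2; the conditions do not enolise Cα, whose descriptor changes to R only because the substituent priorities change.

Step 7
Reactants: 13
Product: 15 [(2S,3S)-2-[bis(4-benzyloxyphenyl)methyl]-3-(tert-butyldimethylsilyloxy)-3-(2,4,6-tris(benzyloxy)phenyl)propyl]triphenylphosphonium triflate, via primary triflate 14 (not isolated)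
Conditions: Tf2O, 2,6-di-tert-butyl-4-methylpyridine, CH2Cl2, −78 °C; then PPh3 (3 equiv), −78 °C → rt
Reagents that add atoms: triflic anhydride, O=S(=O)(OS(=O)(=O)C(F)(F)F)C(F)(F)F; triphenylphosphine, c1ccc(cc1)P(c1ccccc1)c1ccccc1
Why: Triflation of the primary alcohol, then SN2 displacement of triflate by PPh3; the triflate is reactive enough for substitution at this β-branched carbon at or below room temperature, and the hindered pyridine base is not alkylated and keeps the medium from ionising the benzylic silyl ether.

Step 8
Reactants: 16 methyl 2,4,6-trihydroxybenzoate; 17 benzyl bromide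
Product: 18 methyl 2,4-bis(benzyloxy)-6-hydroxybenzoate
Conditions: 17 (2.05 equiv), K2CO3, acetone, reflux
Reagents that add atoms: none
Why: Williamson ether synthesis with two equivalents of 17; the 4-hydroxyl and one ortho hydroxyl react, while the remaining ortho hydroxyl, hydrogen-bonded to the ester carbonyl, is the least nucleophilic and stays free.

Step 9
Reactants: 18
Product: 19 2,4-bis(benzyloxy)-6-hydroxybenzoic acid
Conditions: KOH, DMSO/H2O, 80 °C; then 1 M HCl, 0 °C
Reagents that add atoms: potassium hydroxide, [K+].[OH-]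
Why: Saponification of a hindered salicylate ester under forcing alkaline conditions; acidification in the cold avoids decarboxylation of the electron-rich benzoic acid.

Step 10
Reactants: 19
Product: 20 2-acetoxy-4,6-bis(benzyloxy)benzoic acid
Conditions: Ac2O, pyridine, DMAP (cat.), CH2Cl2, 0 °C → rt; then H2O/THF
Reagents that add atoms: acetic anhydride, CC(=O)OC(C)=O
Why: O-Acetylation of the phenol by pyridine/DMAP acyl transfer; the aqueous stir hydrolyses any mixed carboxylic anhydride, and the acetate keeps the phenol out of the ylide acylation.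

Step 11
Reactants: 20
Product: 21 2-acetoxy-4,6-bis(benzyloxy)benzoyl chloride
Conditions: (COCl)2, DMF (cat.), CH2Cl2, 0 °C → rt
Reagents that add atoms: oxalyl chloride, ClC(=O)C(Cl)=O
Why: Acid chloride formation with oxalyl chloride under DMF catalysis at room temperature, conditions under which ortho-acetoxybenzoic acids are converted without loss of the acetate; 21 is used crude.

Step 12
Reactants: 15; 21
Product: 24 (3S,4S)-1-[2-acetoxy-4,6-bis(benzyloxy)phenyl]-3-[bis(4-benzyloxyphenyl)methyl]-4-(tert-butyldimethylsilyloxy)-4-(2,4,6-tris(benzyloxy)phenyl)-2-(triphenylphosphoranylidene)butan-1-one, via ylide 22 (not isolated), via acylphosphonium chloride 23 (not isolated)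
Conditions: NaN(SiMe3)2 (1.05 equiv), THF, −78 → 0 °C; 21, −78 °C; then NaN(SiMe3)2 (1.0 equiv), −78 → 0 °C
Reagents that add atoms: none
Why: C-Acylation of a non-stabilised phosphorus ylide by an acid chloride to an acylphosphonium salt, followed by its deprotonation to the acyl-stabilised ylide; the second portion of base also returns any phosphonium salt formed by proton transfer to the ylide, so one equivalent of 15 suffices, and the acid chloride reacts far faster than the aryl acetate at −78 °C.

Step 13
Reactants: 24
Product: 25 phenol acylphosphorane (2-hydroxy analogue of 24 with 3S,4S retained)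
Conditions: K2CO3, MeOH/THF, 0 °C
Reagents that add atoms: none
Why: Base-mediated methanolysis (transesterification) of the aryl acetate; at 0 °C the acyl-stabilised ylide neither olefinates the acetate nor reacts with methanol, and silyl and benzyl ethers are inert.

Step 14
Reactants: 25
Product: 26 aryl formate acylphosphorane (2-formyloxy analogue of 25 with 3S,4S retained)
Conditions: AcOCHO (from HCO2H and Ac2O), pyridine, CH2Cl2, −20 → 0 °C; volatiles removed in vacuo
Reagents that add atoms: acetic formic anhydride, CC(=O)OC=O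
Why: O-Formylation of the phenol by the mixed anhydride, which transfers formyl in preference to acetyl because the formyl carbonyl is the more electrophilic and less hindered; the fully substituted ylide carbon cannot be acylated productively, and low temperature with a non-aqueous work-up preserves the hydrolytically labile aryl formate, which is used at once.

Step 15
Reactants: 26
Product: 27 5,7-bis(benzyloxy)-3-[(1S,2R)-3,3-bis(4-benzyloxyphenyl)-1-(tert-butyldimethylsilyloxy)-1-(2,4,6-tris(benzyloxy)phenyl)propan-2-yl]-4H-chromen-4-one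
Conditions: toluene (0.01 M), 90 °C, Ar
Reagents that add atoms: none
Why: The carbon of the acyl-stabilised ylide (future C3) adds to the formate carbonyl carbon (future C2); the betaine closes to an oxaphosphetane fused to the new six-membered ring, and cycloreversion expels triphenylphosphine oxide to leave the C2=C3 double bond. The closest known reaction type is the intramolecular Wittig olefination of the ester carbonyl in ortho-acyloxyaryl acylphosphoranes, which gives 4H-chromen-4-ones on heating; a formate is the most electrophilic member of that ester class. The pyranone ring closes in the 6-exo-trig mode, since the attacked carbonyl carbon becomes a ring atom and its oxygen, which leaves with phosphorus, is exocyclic. No stereocentre is formed; Cα has the ylide carbon and the silyl-protected carbinol as neighbours, so it cannot enolise and is carried through unchanged. The step needs chemoselectivity for olefination of the formate over loss of the formyl group, and this is secured by the ortho relationship of formate and ylide (six-membered transition state), high dilution, the absence of added base and dry toluene. Should the tetrahedral adduct first collapse by formyl transfer to carbon, the released phenoxide re-adds to the new aldehyde and the same betaine is reached, so both paths converge on 27.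

Step 16
Reactants: 27
Product: 28 5,7-bis(benzyloxy)-3-[(1S,2R)-3,3-bis(4-benzyloxyphenyl)-1-hydroxy-1-(2,4,6-tris(benzyloxy)phenyl)propan-2-yl]-4H-chromen-4-one
Conditions: Bu4NF, AcOH, THF, rt → 45 °C
Reagents that add atoms: none
Why: Fluoride cleavage of the silyl ether; buffering with AcOH keeps the medium close to neutral so that the chromone is not opened at C2 and the benzylic alcohol is not ionised.

Step 17
Reactants: 28
Product: 29 5,7-bis(benzyloxy)-3-[(2R)-1,1-bis(4-benzyloxyphenyl)-3-oxo-3-(2,4,6-tris(benzyloxy)phenyl)propan-2-yl]-4H-chromen-4-one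
Conditions: Dess–Martin periodinane, pyridine, CH2Cl2, 0 °C → rt
Reagents that add atoms: none
Why: Dess–Martin oxidation of the secondary benzylic alcohol to the aryl ketone under buffered, essentially neutral conditions, so that the Cα–H bond, acidic from this point on, is not enolised; the spectator carbinol stereocentre disappears.

Step 18
Reactants: 29
Product: 30 5,7-dihydroxy-3-[(2R)-1,1-bis(4-hydroxyphenyl)-3-oxo-3-(2,4,6-trihydroxyphenyl)propan-2-yl]-4H-chromen-4-one (CNP0106875.1)
Conditions: H2 (1 atm), Pd/C (10% Pd on carbon), EtOAc/MeOH, rt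
Reagents that add atoms: none
Why: Catalytic hydrogenolysis of the seven benzyl ethers under neutral conditions; the C2=C3 bond of the chromone is a hindered vinylogous ester double bond that should be reduced far more slowly than O-benzyl bonds are cleaved, and Cα meets neither acid nor base.

## Compound list

1 | (E)-4-(benzyloxy)cinnamic acid | OC(=O)/C=C/c1ccc(OCc2ccccc2)cc1 | starting material
2 | (S)-4-benzyl-2-oxazolidinone | O=C1N[C@@H](Cc2ccccc2)CO1 | starting material
3 | (E)-3-(4-benzyloxyphenyl)prop-2-enoic pivalic anhydride (not isolated) | CC(C)(C)C(=O)OC(=O)/C=C/c1ccc(OCc2ccccc2)cc1 | intermediate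
4 | (S)-4-benzyl-3-[(E)-3-(4-benzyloxyphenyl)prop-2-enoyl]oxazolidin-2-one | O=C(/C=C/c1ccc(OCc2ccccc2)cc1)N1[C@@H](Cc2ccccc2)COC1=O | intermediate
5 | 4-(benzyloxy)phenylmagnesium bromide | Br[Mg]c1ccc(OCc2ccccc2)cc1 | starting material
6 | (S)-4-benzyl-3-[3,3-bis(4-benzyloxyphenyl)propanoyl]oxazolidin-2-one | O=C(CC(c1ccc(OCc2ccccc2)cc1)c1ccc(OCc2ccccc2)cc1)N1[C@@H](Cc2ccccc2)COC1=O | intermediate
7 | 1,3,5-tris(benzyloxy)benzene | c1c(OCc2ccccc2)cc(OCc2ccccc2)cc1OCc1ccccc1 | starting material
8 | N-methyl-N-{[2,4,6-tris(benzyloxy)phenyl]methylidene}methanaminium chloride (not isolated) | C[N+](C)=Cc1c(OCc2ccccc2)cc(OCc2ccccc2)cc1OCc1ccccc1.[Cl-] | intermediate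
9 | 2,4,6-tris(benzyloxy)benzaldehyde | O=Cc1c(OCc2ccccc2)cc(OCc2ccccc2)cc1OCc1ccccc1 | intermediate
10 | (Z)-dibutylboron enolate of 6 (not isolated) | CCCCB(CCCC)O/C(=C\C(c1ccc(OCc2ccccc2)cc1)c1ccc(OCc2ccccc2)cc1)N1[C@@H](Cc2ccccc2)COC1=O | intermediate
11 | (S)-4-benzyl-3-[(2S,3S)-2-[bis(4-benzyloxyphenyl)methyl]-3-hydroxy-3-(2,4,6-tris(benzyloxy)phenyl)propanoyl]oxazolidin-2-one | O=C([C@H]([C@H](O)c1c(OCc2ccccc2)cc(OCc2ccccc2)cc1OCc1ccccc1)C(c1ccc(OCc2ccccc2)cc1)c1ccc(OCc2ccccc2)cc1)N1[C@@H](Cc2ccccc2)COC1=O | intermediate
12 | (S)-4-benzyl-3-[(2S,3S)-2-[bis(4-benzyloxyphenyl)methyl]-3-(tert-butyldimethylsilyloxy)-3-(2,4,6-tris(benzyloxy)phenyl)propanoyl]oxazolidin-2-one | O=C([C@H]([C@H](O[Si](C)(C)C(C)(C)C)c1c(OCc2ccccc2)cc(OCc2ccccc2)cc1OCc1ccccc1)C(c1ccc(OCc2ccccc2)cc1)c1ccc(OCc2ccccc2)cc1)N1[C@@H](Cc2ccccc2)COC1=O | intermediate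
13 | (2R,3S)-2-[bis(4-benzyloxyphenyl)methyl]-3-(tert-butyldimethylsilyloxy)-3-(2,4,6-tris(benzyloxy)phenyl)propan-1-ol | OC[C@H]([C@H](O[Si](C)(C)C(C)(C)C)c1c(OCc2ccccc2)cc(OCc2ccccc2)cc1OCc1ccccc1)C(c1ccc(OCc2ccccc2)cc1)c1ccc(OCc2ccccc2)cc1 | intermediate
14 | (2R,3S)-2-[bis(4-benzyloxyphenyl)methyl]-3-(tert-butyldimethylsilyloxy)-3-(2,4,6-tris(benzyloxy)phenyl)propyl trifluoromethanesulfonate (not isolated) | FC(F)(F)S(=O)(=O)OC[C@H]([C@H](O[Si](C)(C)C(C)(C)C)c1c(OCc2ccccc2)cc(OCc2ccccc2)cc1OCc1ccccc1)C(c1ccc(OCc2ccccc2)cc1)c1ccc(OCc2ccccc2)cc1 | intermediate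
15 | [(2S,3S)-2-[bis(4-benzyloxyphenyl)methyl]-3-(tert-butyldimethylsilyloxy)-3-(2,4,6-tris(benzyloxy)phenyl)propyl]triphenylphosphonium triflate | [O-]S(=O)(=O)C(F)(F)F.c1ccc(cc1)[P+](c1ccccc1)(c1ccccc1)C[C@H]([C@H](O[Si](C)(C)C(C)(C)C)c1c(OCc2ccccc2)cc(OCc2ccccc2)cc1OCc1ccccc1)C(c1ccc(OCc2ccccc2)cc1)c1ccc(OCc2ccccc2)cc1 | intermediate
16 | methyl 2,4,6-trihydroxybenzoate | COC(=O)c1c(O)cc(O)cc1O | starting material
17 | benzyl bromide | BrCc1ccccc1 | starting material
18 | methyl 2,4-bis(benzyloxy)-6-hydroxybenzoate | COC(=O)c1c(O)cc(OCc2ccccc2)cc1OCc1ccccc1 | intermediate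
19 | 2,4-bis(benzyloxy)-6-hydroxybenzoic acid | OC(=O)c1c(O)cc(OCc2ccccc2)cc1OCc1ccccc1 | intermediate
20 | 2-acetoxy-4,6-bis(benzyloxy)benzoic acid | CC(=O)Oc1cc(OCc2ccccc2)cc(OCc2ccccc2)c1C(O)=O | intermediate
21 | 2-acetoxy-4,6-bis(benzyloxy)benzoyl chloride | CC(=O)Oc1cc(OCc2ccccc2)cc(OCc2ccccc2)c1C(Cl)=O | intermediate
22 | [(2S,3S)-2-[bis(4-benzyloxyphenyl)methyl]-3-(tert-butyldimethylsilyloxy)-3-(2,4,6-tris(benzyloxy)phenyl)propylidene]triphenylphosphorane (not isolated) | c1ccc(cc1)P(c1ccccc1)(c1ccccc1)=C[C@H]([C@H](O[Si](C)(C)C(C)(C)C)c1c(OCc2ccccc2)cc(OCc2ccccc2)cc1OCc1ccccc1)C(c1ccc(OCc2ccccc2)cc1)c1ccc(OCc2ccccc2)cc1 | intermediate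
23 | [(3S,4S)-1-[2-acetoxy-4,6-bis(benzyloxy)phenyl]-3-[bis(4-benzyloxyphenyl)methyl]-4-(tert-butyldimethylsilyloxy)-1-oxo-4-(2,4,6-tris(benzyloxy)phenyl)butan-2-yl]triphenylphosphonium chloride, both epimers at the phosphorus-bearing carbon (not isolated) | [Cl-].CC(=O)Oc1cc(OCc2ccccc2)cc(OCc2ccccc2)c1C(=O)C([P+](c1ccccc1)(c1ccccc1)c1ccccc1)[C@H]([C@H](O[Si](C)(C)C(C)(C)C)c1c(OCc2ccccc2)cc(OCc2ccccc2)cc1OCc1ccccc1)C(c1ccc(OCc2ccccc2)cc1)c1ccc(OCc2ccccc2)cc1 | intermediate
24 | (3S,4S)-1-[2-acetoxy-4,6-bis(benzyloxy)phenyl]-3-[bis(4-benzyloxyphenyl)methyl]-4-(tert-butyldimethylsilyloxy)-4-(2,4,6-tris(benzyloxy)phenyl)-2-(triphenylphosphoranylidene)butan-1-one | CC(=O)Oc1cc(OCc2ccccc2)cc(OCc2ccccc2)c1C(=O)C(=P(c1ccccc1)(c1ccccc1)c1ccccc1)[C@H]([C@H](O[Si](C)(C)C(C)(C)C)c1c(OCc2ccccc2)cc(OCc2ccccc2)cc1OCc1ccccc1)C(c1ccc(OCc2ccccc2)cc1)c1ccc(OCc2ccccc2)cc1 | intermediate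
25 | (3S,4S)-1-[2,4-bis(benzyloxy)-6-hydroxyphenyl]-3-[bis(4-benzyloxyphenyl)methyl]-4-(tert-butyldimethylsilyloxy)-4-(2,4,6-tris(benzyloxy)phenyl)-2-(triphenylphosphoranylidene)butan-1-one | Oc1cc(OCc2ccccc2)cc(OCc2ccccc2)c1C(=O)C(=P(c1ccccc1)(c1ccccc1)c1ccccc1)[C@H]([C@H](O[Si](C)(C)C(C)(C)C)c1c(OCc2ccccc2)cc(OCc2ccccc2)cc1OCc1ccccc1)C(c1ccc(OCc2ccccc2)cc1)c1ccc(OCc2ccccc2)cc1 | intermediate
26 | (3S,4S)-1-[2,4-bis(benzyloxy)-6-(formyloxy)phenyl]-3-[bis(4-benzyloxyphenyl)methyl]-4-(tert-butyldimethylsilyloxy)-4-(2,4,6-tris(benzyloxy)phenyl)-2-(triphenylphosphoranylidene)butan-1-one (precursor of the key step) | O=COc1cc(OCc2ccccc2)cc(OCc2ccccc2)c1C(=O)C(=P(c1ccccc1)(c1ccccc1)c1ccccc1)[C@H]([C@H](O[Si](C)(C)C(C)(C)C)c1c(OCc2ccccc2)cc(OCc2ccccc2)cc1OCc1ccccc1)C(c1ccc(OCc2ccccc2)cc1)c1ccc(OCc2ccccc2)cc1 | intermediate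
27 | 5,7-bis(benzyloxy)-3-[(1S,2R)-3,3-bis(4-benzyloxyphenyl)-1-(tert-butyldimethylsilyloxy)-1-(2,4,6-tris(benzyloxy)phenyl)propan-2-yl]-4H-chromen-4-one (product of the key step) | CC(C)(C)[Si](C)(C)O[C@H](c1c(OCc2ccccc2)cc(OCc2ccccc2)cc1OCc1ccccc1)[C@@H](c1coc2cc(OCc3ccccc3)cc(OCc3ccccc3)c2c1=O)C(c1ccc(OCc2ccccc2)cc1)c1ccc(OCc2ccccc2)cc1 | intermediate
28 | 5,7-bis(benzyloxy)-3-[(1S,2R)-3,3-bis(4-benzyloxyphenyl)-1-hydroxy-1-(2,4,6-tris(benzyloxy)phenyl)propan-2-yl]-4H-chromen-4-one | O[C@H](c1c(OCc2ccccc2)cc(OCc2ccccc2)cc1OCc1ccccc1)[C@@H](c1coc2cc(OCc3ccccc3)cc(OCc3ccccc3)c2c1=O)C(c1ccc(OCc2ccccc2)cc1)c1ccc(OCc2ccccc2)cc1 | intermediate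
29 | 5,7-bis(benzyloxy)-3-[(2R)-1,1-bis(4-benzyloxyphenyl)-3-oxo-3-(2,4,6-tris(benzyloxy)phenyl)propan-2-yl]-4H-chromen-4-one | O=C(c1c(OCc2ccccc2)cc(OCc2ccccc2)cc1OCc1ccccc1)[C@@H](c1coc2cc(OCc3ccccc3)cc(OCc3ccccc3)c2c1=O)C(c1ccc(OCc2ccccc2)cc1)c1ccc(OCc2ccccc2)cc1 | intermediate
30 | 5,7-dihydroxy-3-[(2R)-1,1-bis(4-hydroxyphenyl)-3-oxo-3-(2,4,6-trihydroxyphenyl)propan-2-yl]-4H-chromen-4-one (CNP0106875.1) | O=C(c1c(O)cc(O)cc1O)[C@@H](c1coc2cc(O)cc(O)c2c1=O)C(c1ccc(O)cc1)c1ccc(O)cc1 | target

## Step count and least certain steps

Total step count: 18. Longest linear sequence: 13 steps (steps 1, 2, 4–7 and 12–18).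

**Step 15 (key step).** The most likely failure is loss of the formyl group before the C–C bond forms. It can go by base-induced decarbonylation, by transfer to the enolate oxygen of the ylide or by adventitious water. Attack by the hindered, fully substituted ylide carbon is slow, so the phenol would be returned.
Fallback: close the ring at O1–C2 instead. The route is left at phenol 25. Alkaline hydrolysis of its C=P bond (NaOH, aqueous THF/MeOH, 50 °C) should give the ketone (3S,4S)-1-[2,4-bis(benzyloxy)-6-hydroxyphenyl]-3-[bis(4-benzyloxyphenyl)methyl]-4-(tert-butyldimethylsilyloxy)-4-(2,4,6-tris(benzyloxy)phenyl)butan-1-one F1, in which Cα is β to the carbonyl and cannot enolise. Condensation of its methylene with N,N-dimethylformamide dimethyl acetal (toluene, 100 °C) should give the 2-(dimethylaminomethylene) ketone F2. F2 cyclises on silica gel with loss of dimethylamine, and the route is rejoined at chromone 27.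

**Step 12 (ylide acylation).** Both partners are hindered, the ylide carbon by the branched Cα and the acid chloride by its two ortho substituents. Acylation may therefore be slow enough for proton transfer to the ylide and attack on the acetate to compete.
Fallback: change the acyl donor. The route is left at acid 19 and salt 15. Acid 19 is converted (acetone, SOCl2, DMAP, 1,2-dimethoxyethane, 0 °C → rt) into 5,7-bis(benzyloxy)-2,2-dimethyl-4H-1,3-benzodioxin-4-one F3. Its planar lactone carbonyl is attacked by ylide 22, acetone is lost, and the released phenoxide deprotonates the acylphosphonium ion. The route is rejoined at phenol 25, and steps 10, 11 and 13 are no longer needed.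

**Step 7 (phosphonium salt).** Attack of PPh3 at the β-branched carbon may be outrun by participation of an ortho benzyloxy oxygen. That would form a six-membered cyclic oxonium ion and then lose the benzyl group.
Fallback: use a less ionising leaving group. The route is left at alcohol 13. Appel iodination (I2, PPh3, imidazole, toluene) gives tert-butyl{[(1S,2S)-2-[bis(4-benzyloxyphenyl)methyl]-3-iodo-1-(2,4,6-tris(benzyloxy)phenyl)propyl]oxy}dimethylsilane F4. Thermal quaternisation (PPh3, iPr2NEt, MeCN, 90 °C, sealed tube) gives [(2S,3S)-2-[bis(4-benzyloxyphenyl)methyl]-3-(tert-butyldimethylsilyloxy)-3-(2,4,6-tris(benzyloxy)phenyl)propyl]triphenylphosphonium iodide F5. Deprotonation of F5 gives ylide 22, and the route is rejoined at 24.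

**Step 4 (aldol).** Aldehyde 9 is deactivated by three alkoxy donors and flanked by two ortho substituents, and the enolate carries a bulky α-substituent. Low conversion, or reversal and dehydration of the benzylic aldolate, is therefore possible.
Fallback: change the aldol manifold, from 6 and 9 to the same adduct 11, with no new compound. The chlorotitanium enolate of 6 (TiCl4, iPr2NEt, N-methylpyrrolidinone, CH2Cl2, −78 → 0 °C) is used, in which the aldehyde is bound and activated at a strongly Lewis acidic tetravalent titanium centre. The reaction is quenched cold to avoid ionisation.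

**Step 18 (hydrogenolysis).** Over-reduction of C2=C3 to the chromanone, or incomplete cleavage of the hindered ortho benzyl ethers, may occur.
Fallback: a non-reductive debenzylation from 29 to 30 with BCl3 and pentamethylbenzene as cation scavenger (CH2Cl2, −78 °C); no new compound is made.

## Further compounds

F1 | step 15 | (3S,4S)-1-[2,4-bis(benzyloxy)-6-hydroxyphenyl]-3-[bis(4-benzyloxyphenyl)methyl]-4-(tert-butyldimethylsilyloxy)-4-(2,4,6-tris(benzyloxy)phenyl)butan-1-one | Oc1cc(OCc2ccccc2)cc(OCc2ccccc2)c1C(=O)C[C@H]([C@H](O[Si](C)(C)C(C)(C)C)c1c(OCc2ccccc2)cc(OCc2ccccc2)cc1OCc1ccccc1)C(c1ccc(OCc2ccccc2)cc1)c1ccc(OCc2ccccc2)cc1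
F2 | step 15 | 2-(dimethylaminomethylene) derivative of F1 (enaminone) | CN(C)C=C(C(=O)c1c(O)cc(OCc2ccccc2)cc1OCc1ccccc1)[C@H]([C@H](O[Si](C)(C)C(C)(C)C)c1c(OCc2ccccc2)cc(OCc2ccccc2)cc1OCc1ccccc1)C(c1ccc(OCc2ccccc2)cc1)c1ccc(OCc2ccccc2)cc1
F3 | step 12 | 5,7-bis(benzyloxy)-2,2-dimethyl-4H-1,3-benzodioxin-4-one | CC1(C)Oc2cc(OCc3ccccc3)cc(OCc3ccccc3)c2C(=O)O1
F4 | step 7 | tert-butyl{[(1S,2S)-2-[bis(4-benzyloxyphenyl)methyl]-3-iodo-1-(2,4,6-tris(benzyloxy)phenyl)propyl]oxy}dimethylsilane | IC[C@H]([C@H](O[Si](C)(C)C(C)(C)C)c1c(OCc2ccccc2)cc(OCc2ccccc2)cc1OCc1ccccc1)C(c1ccc(OCc2ccccc2)cc1)c1ccc(OCc2ccccc2)cc1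
F5 | step 7 | [(2S,3S)-2-[bis(4-benzyloxyphenyl)methyl]-3-(tert-butyldimethylsilyloxy)-3-(2,4,6-tris(benzyloxy)phenyl)propyl]triphenylphosphonium iodide | [I-].c1ccc(cc1)[P+](c1ccccc1)(c1ccccc1)C[C@H]([C@H](O[Si](C)(C)C(C)(C)C)c1c(OCc2ccccc2)cc(OCc2ccccc2)cc1OCc1ccccc1)C(c1ccc(OCc2ccccc2)cc1)c1ccc(OCc2ccccc2)cc1
F0 | step 4 | none | none
F0 | step 18 | none | none
A1 | alternative 1 | (2S)-2-[bis(4-hydroxyphenyl)methyl]-1,4-bis(2,4,6-trihydroxyphenyl)butane-1,4-dione | O=C(c1c(O)cc(O)cc1O)[C@@H](CC(=O)c1c(O)cc(O)cc1O)C(c1ccc(O)cc1)c1ccc(O)cc1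
A2 | alternative 1 | (2S)-2-[bis(4-hydroxyphenyl)methyl]butanedioic acid | OC(=O)[C@@H](CC(O)=O)C(c1ccc(O)cc1)c1ccc(O)cc1
A3 | alternative 1 | phloroglucinol | Oc1cc(O)cc(O)c1
A4 | alternative 2 | (3R)-5,7-dimethoxy-3-[(2R)-1,1-bis(4-methoxyphenyl)-3-oxo-3-(2,4,6-trimethoxyphenyl)propan-2-yl]-2,3-dihydro-4H-chromen-4-one | O=C(c1c(OC)cc(OC)cc1OC)[C@@H]([C@@H]1COc2cc(OC)cc(OC)c2C1=O)C(c1ccc(OC)cc1)c1ccc(OC)cc1
A5 | alternative 2 | 2-{[4,4-bis(4-methoxyphenyl)-3-(2,4,6-trimethoxybenzoyl)but-2-en-1-yl]oxy}-4,6-dimethoxybenzaldehyde (alkene geometry left open) | O=Cc1c(OC)cc(OC)cc1OCC=C(C(=O)c1c(OC)cc(OC)cc1OC)C(c1ccc(OC)cc1)c1ccc(OC)cc1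
A6 | alternative 3 | (2S)-2-[bis(4-methoxyphenyl)methyl]-4-(2-ethoxy-4,6-dihydroxyphenyl)-1-(2,4,6-trimethoxyphenyl)butane-1,4-dione | CCOc1cc(O)cc(O)c1C(=O)C[C@H](C(=O)c1c(OC)cc(OC)cc1OC)C(c1ccc(OC)cc1)c1ccc(OC)cc1
A7 | alternative 3 | (5S)-5-[bis(4-methoxyphenyl)methyl]-1-ethoxy-6-(2,4,6-trimethoxyphenyl)hex-1-yne-3,6-dione | CCOC#CC(=O)C[C@H](C(=O)c1c(OC)cc(OC)cc1OC)C(c1ccc(OC)cc1)c1ccc(OC)cc1
A8 | alternative 3 | 1-methoxy-1,3-bis(trimethylsilyloxy)buta-1,3-diene | COC(O[Si](C)(C)C)=CC(=C)O[Si](C)(C)C
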